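(The runs stem from a simulated flask for substances that don't exist; scatter was added.)

The vessel is closed, stirred and isothermal, and I want the target it holds at 12 d for three loadings of initiator.

common to all: substrate 0.013 M

| charge | reagent | initiator | remark | time |
|---|---|---|---|---|
| spring | 1.5 equiv | 1.6 mol% | run made earlier |  |
| midnight | 1.5 equiv | 5.8 mol% | run made earlier |  |
| theta | 1.50 equiv | 1.2 mol% |  | 12 d |
| eta | 1.50 equiv | 2.5 mol% |  | 12 d |
| alpha | 1.50 equiv | 5 mol% |  | 12 d |

| run | time / d | target / % |
|---|---|---|
| spring | 0.625 | 13.2 |
| spring | 1.04 | 18.0 |
| spring | 1.67 | 19.6 |
| spring | 2.50 | 21.1 |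
| spring | 4.00 | 22.7 |
| spring | 6.00 | 21.5 |
| spring | 8.00 | 21.8 |
| midnight | 1.25 | 27.0 |
| midnight | 2.50 | 28.6 |
| midnight | 4.00 | 29.7 |
| midnight | 5.00 | 30.3 |
| midnight | 6.00 | 29.8 |
| midnight | 8.00 | 29.1 |

(standard deviation of a reading: 0.5 percentage points)

* amount of target at the end, in percent of the substrate charged for theta, eta, alpha, in this order
* the shape of the row from first to last (rises, then falls / falls, then rises / rises all the way / hardly changes / falls all the way)

- percent here means substrate units held: one ended chains or side product counts as two
- the earlier runs were read with a standard deviation of 0.5 percentage points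
- steps under discussion: initiator -> 2 initiating radical; substrate + initiating radical -> capped initiator + first chain carrier; reagent + first chain carrier <-> target + second chain carrier; substrate + second chain carrier -> released group + first chain carrier; 2 first chain carrier -> ended chains; substrate + target -> side product
- "hardly changes" means that all values lie within two and a half points (for a concentration: within two and a half percent of the largest)

I read the earlier runs as a ladder of time scales. The fastest rung is the rise: spring reaches 13.2% by 0.625 d, and midnight reaches 27.0% by 1.25 d. Next comes the bend: from 1.04 d to 4.00 d, spring's readings gain 4.7 percentage points. The slowest rung is the flat end: the readings at 4.00 d and 8.00 d in spring differ by 0.9 points, and a single reading scatters by 0.5 points, so I can't read a trend there. So I treat each run from 4.00 d on as a plateau and carry it unchanged to 12 d.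

The plateau means are 22.0% for spring and 29.7% for midnight. My one quantity is the plateau exponent, the slope of ln(plateau) against ln(loading) at this charge of substrate and reagent. It comes to 0.234. Scaling spring's plateau by it, I commit to 20.6% for theta, 24.4% for eta and 28.7% for alpha. The exponent is positive, so more initiator gives more target on this reckoning, and the row rises. Theta's loading lies below both runs, so that point is an extrapolation.

The forecast gives 19.5%, 23.6% and 27.7%, lower than my values, with the shape rises all the way, and says “the row rises throughout”.

The flask gives 20.3%, 24.4% and 28.8%: the row rises all the way.

    initiator → 2 initiating radical (k = 4.20 × 10⁻⁷ s⁻¹)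
    substrate + initiating radical → capped initiator + first chain carrier (k = 79000 M⁻¹ s⁻¹)
    reagent + first chain carrier ⇌ target + second chain carrier (K = 0.0920, k = 2900 M⁻¹ s⁻¹)
    substrate + second chain carrier → released group + first chain carrier (k = 5100 M⁻¹ s⁻¹)
    2 first chain carrier → ended chains (k = 5.30 × 10⁷ M⁻¹ s⁻¹)
    substrate + target → side product (k = 7.50 × 10⁻⁴ M⁻¹ s⁻¹)

In theta at 12.0 d, the substrate, the limiting reagent, is down to 1.45% of its charge, side product holds 77.4% and target holds 20.3%. Carried from eta's result to alpha's loading of 5 mol%, the plateau exponent gives 28.7%, and alpha stands at 28.8%.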